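**Retrosynthetic overview**
1. Feature: the only ring is a 3,6-dihydro-2H-pyran (O1, C2 stereocentre, C3H2, C4H=C5, C6H2). It is formally an aldehyde + 2-alkylbutadiene adduct, but the chain sits on C5 beside the O-bound C6H2, the orientation a plain 2-alkyldiene disfavours. A silyloxy group placed on C4 and removed later enforces it.
2. C2 side chain: acrylic acid ⇐ methyl acrylate ⇐ (Pd, CO, MeOH) 1-alken-2-yl triflate ⇐ methyl ketone ⇐ Weinreb amide ⇐ C2 ethyl ester.
3. C4–H ⇐ C4–OTf ⇐ C4–OTBS, with the C4=C5 position carried unchanged from the enol silane.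
4. Ring (closed once, in the key step): C2–C3 and O1–C6 ⇐ ethyl glyoxylate + 2-TBSO-3-homofarnesylbuta-1,3-diene under [Cu((S,S)-tBu-box)](SbF6)2, which also sets C2.
5. Diene ⇐ α-methylene ketone ⇐ Stille coupling of the kinetic enol triflate of (E,E)-farnesylacetone with a 1-ethoxyvinylstannane; farnesylacetone ⇐ (E,E)-farnesol + ethyl acetoacetate.

Key step: step 7

Conventions: homofarnesyl = (3E,7E)-4,8,12-trimethyltrideca-3,7,11-trien-1-yl. Ring atoms are O1, C2–C6; chain atoms are C1' (on C5), C2', C3'=C4' and so on. TBS = tert-butyldimethylsilyl, Tf = trifluoromethanesulfonyl. tBu-box = 2,2'-(propane-2,2-diyl)bis(4-tert-butyl-4,5-dihydrooxazole).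
Assumption: the (S,S)-tBu-box copper catalyst is taken to expose the Si face of chelated ethyl glyoxylate, as in its glyoxylate-ene and pyruvate aldol reactions. If the adduct proved to be (2R), the equally available (R,R)-ligand would be used and nothing else changes.

Step 1
Reactants: 1 (2E,6E)-farnesol
Product: 2 (2E,6E)-farnesyl bromide
Conditions: PBr3 (0.4 equiv), Et2O, −10 → 0 °C, used crude
Reagents that add atoms: phosphorus tribromide, BrP(Br)Br
Why: PBr3 activates the primary allylic hydroxyl group and bromide displaces it by SN2 at low temperature (alcohol-to-bromide substitution), which should leave both E alkenes untouched and avoid allylic transposition.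

Step 2
Reactants: 2 (2E,6E)-farnesyl bromide; 3 ethyl acetoacetate
Product: 5 ethyl (4E,8E)-2-acetyl-5,9,13-trimethyltetradeca-4,8,12-trienoate (racemic at C2), via sodium enolate of ethyl acetoacetate 4 (not isolated)
Conditions: 3 (1.5 equiv), NaH, THF, 0 °C; then 2, 0 °C → rt
Reagents that add atoms: none
Why: In this acetoacetic ester alkylation the soft stabilised enolate attacks the primary allylic bromide at carbon by SN2, excess 3 suppresses double alkylation, and the racemic centre formed is removed in step 3.

Step 3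
Reactants: 5 ethyl (4E,8E)-2-acetyl-5,9,13-trimethyltetradeca-4,8,12-trienoate
Product: 7 (5E,9E)-6,10,14-trimethylpentadeca-5,9,13-trien-2-one (farnesylacetone), via beta-keto acid 6 (not isolated)
Conditions: KOH, MeOH–H2O, 60 °C; then 1 M HCl to pH 5, rt
Reagents that add atoms: none
Why: Saponification followed by cyclic six-centre decarboxylation of the β-keto acid (ketonic cleavage of the acetoacetic ester synthesis) leaves the methyl ketone, and the isolated trisubstituted alkenes tolerate base and brief dilute acid.

Step 4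
Reactants: 7 farnesylacetone
Product: 9 (5E,9E)-6,10,14-trimethylpentadeca-1,5,9,13-tetraen-2-yl trifluoromethanesulfonate, via lithium enolate 8 (not isolated)
Conditions: LiN(iPr)2, THF, −78 °C (7 added to the base); then PhNTf2, −78 → 0 °C
Reagents that add atoms: N-phenylbis(trifluoromethanesulfonimide), O=S(=O)(N(c1ccccc1)S(=O)(=O)C(F)(F)F)C(F)(F)F
Why: In this kinetic enol triflate formation the hindered amide removes a methyl proton rather than a C3 methylene proton at −78 °C, and O-sulfonylation fixes the terminal 1-alken-2-yl triflate.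

Step 5
Reactants: 9 the 1-alken-2-yl triflate; 10 tributyl(1-ethoxyvinyl)stannane
Product: 12 (6E,10E)-7,11,15-trimethyl-3-methylidenehexadeca-6,10,14-trien-2-one, via 2-ethoxydiene 11 (not isolated)
Conditions: Pd(PPh3)4 (5 mol %), LiCl, THF, 65 °C; then 1 M HCl, THF, 0 °C; used at once
Reagents that add atoms: water, O
Why: Stille coupling of a vinyl triflate with an α-alkoxyvinylstannane (LiCl for turnover) forms the central diene bond, Heck closure onto the chain being limited to disfavoured 4-exo or 5-endo modes, and dilute acid then protonates the CH2 terminus of the ethyl enol ether and hydrolyses it to the α-methylene ketone.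

Step 6
Reactants: 12 the α-methylene ketone
Product: 13 tert-butyldimethyl{[(6E,10E)-7,11,15-trimethyl-3-methylidenehexadeca-1,6,10,14-tetraen-2-yl]oxy}silane
Conditions: TBSOTf, Et3N, CH2Cl2, 0 °C; chromatography on Et3N-deactivated silica, then removal of all amine under vacuum
Reagents that add atoms: tert-butyldimethylsilyl trifluoromethanesulfonate, CC(C)(C)[Si](C)(C)OS(=O)(=O)C(F)(F)F
Why: In this soft enolisation TBSOTf silylates the carbonyl oxygen and Et3N removes a proton from the methyl group, the only position from which the activated enone can lose one, so the 2-silyloxy-1,3-diene is the only possible enol silane.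

Step 7
Reactants: 13 the 2-silyloxy-3-homofarnesyldiene; 14 ethyl glyoxylate
Product: 15 ethyl (2S)-4-[(tert-butyldimethylsilyl)oxy]-5-homofarnesyl-3,6-dihydro-2H-pyran-2-carboxylate
Conditions: [Cu((S,S)-tBu-box)](SbF6)2 (10 mol %, from CuCl2, AgSbF6 and the ligand), 14 (monomer freshly distilled from the commercial toluene solution, 1.05 equiv), CH2Cl2, −78 → −40 °C; filtration through Et3N-deactivated silica
Reagents that add atoms: none
Why: Ethyl glyoxylate chelates the divalent copper centre of the square-planar tBu-box complex through its two carbonyl oxygens, and C1 of 13, the enol-silane terminus and most nucleophilic diene carbon, bonds to the formyl carbon (C2–C3) while the aldehyde oxygen bonds to the methylidene carbon (O1–C6), either in one asynchronous [4+2] event or by a Mukaiyama aldol addition followed by capture of the silyloxyallyl cation, both of which lead to 15. The closest known reaction types are the copper bis(oxazoline)-catalysed oxa-Diels–Alder, carbonyl-ene and Mukaiyama aldol reactions of glyoxylate and pyruvate esters and the chiral-Lewis-acid oxa-Diels–Alder reactions of aldehydes with 2-silyloxydienes that carry no 1-alkoxy group. The one ring closes as a six-membered [4+2] cycloaddition (6-endo O-closure in the stepwise reading), helped by the 2,3-disubstitution that makes the s-cis diene easy to reach, and it leaves the alkene at C4=C5 as a tetrasubstituted TBS enol ether. C2, the only new stereocentre, is controlled by the ligand: the tert-butyl groups of the (S,S)-ligand shield the Re face of the chelated aldehyde, so that C3 adds to the Si face and C2 becomes S. The regioselectivity needed (O1 on the CH2 beside the chain-bearing carbon) is secured by the silyloxy donor on C4, which outweighs the opposite and weaker bias of the alkyl group. The chemoselectivity needed (no glyoxylate-ene reaction at the three trisubstituted chain alkenes, no open-chain aldol product) is secured by the much higher nucleophilicity of the enol silane, the low temperature, the absence of excess glyoxylate and the bulk of the TBS group, which slows silyl transfer to the aldolate oxygen.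

Step 8
Reactants: 15 the silyl enol ether cycloadduct
Product: 17 ethyl (2S)-5-homofarnesyl-4-(trifluoromethanesulfonyloxy)-3,6-dihydro-2H-pyran-2-carboxylate, via caesium enolate 16 (not isolated)
Conditions: CsF (flame-dried), PhNTf2, DME, rt
Reagents that add atoms: N-phenylbis(trifluoromethanesulfonimide), O=S(=O)(N(c1ccccc1)S(=O)(=O)C(F)(F)F)C(F)(F)F
Why: In this fluoride-triggered exchange of a silyl enol ether for an enol triflate, fluoride attacks silicon and releases the C4=C5 enolate regiospecifically while PhNTf2 already present sulfonylates it on oxygen at once, so enolate migration towards C3 or proton loss at C2 should not intervene, and the ester, which rules out MeLi, is tolerated.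

Step 9
Reactants: 17 the C4 enol triflate
Product: 18 ethyl (2S)-5-homofarnesyl-3,6-dihydro-2H-pyran-2-carboxylate
Conditions: Pd(PPh3)4 (5 mol %), LiCl, Bu3SnH, THF, rt → 50 °C
Reagents that add atoms: none
Why: In this palladium-catalysed hydrogenolysis of an enol triflate, oxidative addition, chloride exchange, very fast Sn–H transmetalation and reductive elimination put H on C4 with the alkene held at C4=C5, and the tin hydride is chosen over formate because its faster hydride delivery should outrun 5-exo carbopalladation of the C3'=C4' chain alkene by the C4 vinylpalladium species.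

Step 10
Reactants: 18 the dihydropyran ethyl ester
Product: 19 (2S)-5-homofarnesyl-N-methoxy-N-methyl-3,6-dihydro-2H-pyran-2-carboxamide
Conditions: MeNH(OMe)·HCl, iPrMgCl, THF, −20 → 0 °C
Reagents that add atoms: N,O-dimethylhydroxylamine hydrochloride, CNOC.Cl
Why: The Weinreb amide forms by aminolysis of the ester with the chloromagnesium amide made in the flask, a method that leaves α-alkoxy ester stereocentres such as C2 intact at low temperature.

Step 11
Reactants: 19 the Weinreb amide
Product: 21 1-[(2S)-5-homofarnesyl-3,6-dihydro-2H-pyran-2-yl]ethan-1-one, via magnesium chelate of the tetrahedral adduct 20 (not isolated)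
Conditions: MeMgBr, THF, 0 °C; then aq NH4Cl
Reagents that add atoms: methylmagnesium bromide, C[Mg]Br
Why: In this Weinreb ketone synthesis the five-membered chelate persists until the quench, so only one methyl group is added and the ketone is never exposed to the basic reagent, which protects C2.

Step 12
Reactants: 21 the methyl ketone
Product: 23 1-[(2S)-5-homofarnesyl-3,6-dihydro-2H-pyran-2-yl]ethenyl trifluoromethanesulfonate, via potassium enolate 22 (not isolated)
Conditions: KN(SiMe3)2, THF, −78 °C (21 added to the base); then N-(5-chloropyridin-2-yl)bis(trifluoromethanesulfonimide) (Comins reagent), −78 °C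
Reagents that add atoms: Comins reagent, O=S(=O)(N(c1ccc(Cl)cn1)S(=O)(=O)C(F)(F)F)C(F)(F)F
Why: In this kinetic enol triflate formation the bulky base in excess removes a proton from the unhindered methyl group rather than the tertiary C2–H, and the reactive triflating agent traps the terminal enolate at −78 °C before proton exchange could scramble C2.

Step 13
Reactants: 23 the side-chain vinyl triflate
Product: 24 methyl 2-[(2S)-5-homofarnesyl-3,6-dihydro-2H-pyran-2-yl]prop-2-enoate
Conditions: Pd(OAc)2 (5 mol %), PPh3, Et3N, CO (1 atm), MeOH–DMF, rt → 40 °C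
Reagents that add atoms: carbon monoxide, [C-]#[O+]; methanol, CO
Why: In this palladium-catalysed alkoxycarbonylation of a vinyl triflate, oxidative addition, CO insertion and methanolysis of the acylpalladium species build the 2-substituted acrylate, CO insertion being far faster than a strained 4-exo or 5-endo Heck closure onto C4=C5.

Step 14
Reactants: 24 the methyl acrylate
Product: 26 2-[(2S)-5-homofarnesyl-3,6-dihydro-2H-pyran-2-yl]prop-2-enoic acid (target), via lithium carboxylate 25 (not isolated)
Conditions: LiOH, THF–H2O, rt; then 1 M HCl to pH 3, 0 °C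
Reagents that add atoms: lithium hydroxide, [Li+].[OH-]
Why: Saponification (BAc2) cleaves the methyl ester at room temperature, where the α-branched acrylate resists conjugate addition and the C2–H, merely allylic and cross-conjugated to the carboxyl group, is not acidic enough to epimerise.

**Compound list**
1 | (2E,6E)-farnesol | OC/C=C(\C)CC/C=C(\C)CCC=C(C)C | starting material
2 | (2E,6E)-farnesyl bromide | BrC/C=C(\C)CC/C=C(\C)CCC=C(C)C | intermediate
3 | ethyl acetoacetate | CCOC(=O)CC(C)=O | starting material
4 | sodium enolate of ethyl acetoacetate | CCOC(=O)C=C(C)[O-].[Na+] | intermediate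
5 | ethyl (4E,8E)-2-acetyl-5,9,13-trimethyltetradeca-4,8,12-trienoate (racemic) | CCOC(=O)C(C(C)=O)C/C=C(\C)CC/C=C(\C)CCC=C(C)C | intermediate
6 | (4E,8E)-2-acetyl-5,9,13-trimethyltetradeca-4,8,12-trienoic acid | OC(=O)C(C(C)=O)C/C=C(\C)CC/C=C(\C)CCC=C(C)C | intermediate
7 | (5E,9E)-6,10,14-trimethylpentadeca-5,9,13-trien-2-one (farnesylacetone) | CC(=O)CC/C=C(\C)CC/C=C(\C)CCC=C(C)C | intermediate
8 | lithium (5E,9E)-6,10,14-trimethylpentadeca-1,5,9,13-tetraen-2-olate | C=C([O-])CC/C=C(\C)CC/C=C(\C)CCC=C(C)C.[Li+] | intermediate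
9 | (5E,9E)-6,10,14-trimethylpentadeca-1,5,9,13-tetraen-2-yl trifluoromethanesulfonate | C=C(OS(=O)(=O)C(F)(F)F)CC/C=C(\C)CC/C=C(\C)CCC=C(C)C | intermediate
10 | tributyl(1-ethoxyvinyl)stannane | C=C(OCC)[Sn](CCCC)(CCCC)CCCC | starting material
11 | (6E,10E)-2-ethoxy-7,11,15-trimethyl-3-methylidenehexadeca-1,6,10,14-tetraene | C=C(OCC)C(=C)CC/C=C(\C)CC/C=C(\C)CCC=C(C)C | intermediate
12 | (6E,10E)-7,11,15-trimethyl-3-methylidenehexadeca-6,10,14-trien-2-one | CC(=O)C(=C)CC/C=C(\C)CC/C=C(\C)CCC=C(C)C | intermediate
13 | tert-butyldimethyl{[(6E,10E)-7,11,15-trimethyl-3-methylidenehexadeca-1,6,10,14-tetraen-2-yl]oxy}silane | C=C(O[Si](C)(C)C(C)(C)C)C(=C)CC/C=C(\C)CC/C=C(\C)CCC=C(C)C | intermediate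
14 | ethyl glyoxylate | CCOC(=O)C=O | starting material
15 | ethyl (2S)-4-[(tert-butyldimethylsilyl)oxy]-5-[(3E,7E)-4,8,12-trimethyltrideca-3,7,11-trien-1-yl]-3,6-dihydro-2H-pyran-2-carboxylate | CCOC(=O)[C@@H]1CC(O[Si](C)(C)C(C)(C)C)=C(CC/C=C(\C)CC/C=C(\C)CCC=C(C)C)CO1 | intermediate
16 | caesium enolate (C4–O−, C4=C5) of the corresponding (2S)-4-oxo ester | CCOC(=O)[C@@H]1CC([O-])=C(CC/C=C(\C)CC/C=C(\C)CCC=C(C)C)CO1.[Cs+] | intermediate
17 | ethyl (2S)-4-(trifluoromethanesulfonyloxy)-5-[(3E,7E)-4,8,12-trimethyltrideca-3,7,11-trien-1-yl]-3,6-dihydro-2H-pyran-2-carboxylate | CCOC(=O)[C@@H]1CC(OS(=O)(=O)C(F)(F)F)=C(CC/C=C(\C)CC/C=C(\C)CCC=C(C)C)CO1 | intermediate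
18 | ethyl (2S)-5-[(3E,7E)-4,8,12-trimethyltrideca-3,7,11-trien-1-yl]-3,6-dihydro-2H-pyran-2-carboxylate | CCOC(=O)[C@@H]1CC=C(CC/C=C(\C)CC/C=C(\C)CCC=C(C)C)CO1 | intermediate
19 | (2S)-N-methoxy-N-methyl-5-[(3E,7E)-4,8,12-trimethyltrideca-3,7,11-trien-1-yl]-3,6-dihydro-2H-pyran-2-carboxamide | CON(C)C(=O)[C@@H]1CC=C(CC/C=C(\C)CC/C=C(\C)CCC=C(C)C)CO1 | intermediate
20 | bromomagnesium chelate of the tetrahedral adduct of MeMgBr with 19 | CC([O-])(N(C)OC)[C@@H]1CC=C(CC/C=C(\C)CC/C=C(\C)CCC=C(C)C)CO1.[Mg+2].[Br-] | intermediate
21 | 1-{(2S)-5-[(3E,7E)-4,8,12-trimethyltrideca-3,7,11-trien-1-yl]-3,6-dihydro-2H-pyran-2-yl}ethan-1-one | CC(=O)[C@@H]1CC=C(CC/C=C(\C)CC/C=C(\C)CCC=C(C)C)CO1 | intermediate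
22 | potassium terminal enolate of 21 | C=C([O-])[C@@H]1CC=C(CC/C=C(\C)CC/C=C(\C)CCC=C(C)C)CO1.[K+] | intermediate
23 | 1-{(2S)-5-[(3E,7E)-4,8,12-trimethyltrideca-3,7,11-trien-1-yl]-3,6-dihydro-2H-pyran-2-yl}ethenyl trifluoromethanesulfonate | C=C(OS(=O)(=O)C(F)(F)F)[C@@H]1CC=C(CC/C=C(\C)CC/C=C(\C)CCC=C(C)C)CO1 | intermediate
24 | methyl 2-{(2S)-5-[(3E,7E)-4,8,12-trimethyltrideca-3,7,11-trien-1-yl]-3,6-dihydro-2H-pyran-2-yl}prop-2-enoate | C=C(C(=O)OC)[C@@H]1CC=C(CC/C=C(\C)CC/C=C(\C)CCC=C(C)C)CO1 | intermediate
25 | lithium salt of 26 | C=C(C(=O)[O-])[C@@H]1CC=C(CC/C=C(\C)CC/C=C(\C)CCC=C(C)C)CO1.[Li+] | intermediate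
26 | 2-{(2S)-5-[(3E,7E)-4,8,12-trimethyltrideca-3,7,11-trien-1-yl]-3,6-dihydro-2H-pyran-2-yl}prop-2-enoic acid | C=C(C(=O)O)[C@@H]1CC=C(CC/C=C(\C)CC/C=C(\C)CCC=C(C)C)CO1 | target

**Step count**
Total: 14 steps. Longest linear sequence: 14 steps, from (2E,6E)-farnesol. The diene is reached in 6 steps.

**The three steps most likely to fail**

Step 7 (key step).
- What may go wrong: the silyl group may transfer to the copper-bound aldolate oxygen, so that the chain is released open instead of closing the ring. Glyoxylate may attack the chain alkenes in a carbonyl-ene reaction. Facial selectivity may be poor with a diene that lacks a 1-alkoxy donor. Traces of amine carried over from step 6 may deactivate the catalyst.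
- Fallback: the ring is closed by olefin metathesis at C4=C5 instead of by cycloaddition. It sets out from 9 and 14 and comes back to the route at 18, so steps 8 and 9 also fall away.
- Triflate 9 is methoxycarbonylated (Pd(OAc)2, PPh3, Et3N, CO, MeOH–DMF) to methyl (5E,9E)-6,10,14-trimethyl-2-methylidenepentadeca-5,9,13-trienoate F1. Reduction with iBu2AlH (CH2Cl2, −78 °C) gives (5E,9E)-6,10,14-trimethyl-2-methylidenepentadeca-5,9,13-trien-1-ol F2. An Appel reaction (CBr4, PPh3) then gives (5E,9E)-2-(bromomethyl)-6,10,14-trimethylpentadeca-1,5,9,13-tetraene F3.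
- Separately, 14 is allylated with allyltributylstannane under a BINOL–Ti(OiPr)4 catalyst (BINOL enantiomer chosen for 2S) to ethyl (2S)-2-hydroxypent-4-enoate F4.
- Etherification of F4 with F3 is promoted by Ag2O (Et2O, dark), which avoids a basic alkoxide next to the ester. It gives ethyl (2S)-2-{[(5E,9E)-6,10,14-trimethyl-2-methylidenepentadeca-5,9,13-trien-1-yl]oxy}pent-4-enoate F5.
- The second-generation Grubbs catalyst (CH2Cl2, 40 °C) joins the monosubstituted and 1,1-disubstituted alkenes of F5 to give 18. The trisubstituted chain alkenes are too hindered and too badly placed to compete.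

Step 8.
- What may go wrong: desilylation of the hindered TBS enol ether may be slow. Traces of water may protonate the released enolate, which loses the regiochemical information. The ring may open by retro-oxa-Michael cleavage at C6–O1. Proton exchange at C2 may occur before O-sulfonylation.
- Fallback: the enol silane is used as a carbon nucleophile, so neither a free enolate nor palladium is needed. It sets out from 15 and comes back at 18, bypassing steps 8 and 9.
- NBS (1 equiv, THF, −78 °C) brominates C5 of 15 to ethyl (2S)-5-bromo-5-homofarnesyl-4-oxooxane-2-carboxylate F6. Luche reduction (NaBH4, CeCl3·7H2O, MeOH, −78 °C) gives ethyl (2S)-5-bromo-4-hydroxy-5-homofarnesyloxane-2-carboxylate F7. MsCl/Et3N (CH2Cl2, 0 °C) gives ethyl (2S)-5-bromo-5-homofarnesyl-4-(methanesulfonyloxy)oxane-2-carboxylate F8.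
- Activated zinc dust (EtOH, 50 °C) then effects Boord-type reductive 1,2-elimination of Br and OMs to 18.
- The mesylate is needed so that the C4–O bond leaves and not the ring C6–O1 bond. The C5–Br/C4–O pair fixes the alkene at C4=C5.

Step 9.
- What may go wrong: the C4 vinylpalladium intermediate may carbopalladate the C3'=C4' alkene (5-exo Heck closure) before hydride transfer. Palladium may consume the tin hydride as distannane and hydrogen. The ring alkene may migrate.
- Fallback: a C4 alcohol is dehydrated in place of triflate hydrogenolysis. It sets out from 15 and comes back at 18.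
- HF·pyridine buffered with pyridine (THF, 0 °C) cleaves the enol silane to ethyl (2S,5S)-5-homofarnesyl-4-oxooxane-2-carboxylate F9. This is the 2,5-trans diequatorial epimer, towards which the C5 epimers should equilibrate through the enol.
- LiBH(sBu)3 (THF, −78 °C) attacks from the equatorial side and gives the axial alcohol ethyl (2S,4R,5S)-4-hydroxy-5-homofarnesyloxane-2-carboxylate F10.
- POCl3/pyridine (0 °C → rt) removes the alcohol by anti elimination. Loss of the axial C5–H is preferred (Zaitsev orientation, trisubstituted alkene). Any C3=C4 isomer would have to be separated from 18.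

**Further compounds**
F1 | step 7 | methyl (5E,9E)-6,10,14-trimethyl-2-methylidenepentadeca-5,9,13-trienoate | COC(=O)C(=C)CC/C=C(\C)CC/C=C(\C)CCC=C(C)C
F2 | step 7 | (5E,9E)-6,10,14-trimethyl-2-methylidenepentadeca-5,9,13-trien-1-ol | OCC(=C)CC/C=C(\C)CC/C=C(\C)CCC=C(C)C
F3 | step 7 | (5E,9E)-2-(bromomethyl)-6,10,14-trimethylpentadeca-1,5,9,13-tetraene | BrCC(=C)CC/C=C(\C)CC/C=C(\C)CCC=C(C)C
F4 | step 7 | ethyl (2S)-2-hydroxypent-4-enoate | CCOC(=O)[C@@H](O)CC=C
F5 | step 7 | ethyl (2S)-2-{[(5E,9E)-6,10,14-trimethyl-2-methylidenepentadeca-5,9,13-trien-1-yl]oxy}pent-4-enoate | CCOC(=O)[C@@H](OCC(=C)CC/C=C(\C)CC/C=C(\C)CCC=C(C)C)CC=C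
F6 | step 8 | ethyl (2S)-5-bromo-5-homofarnesyl-4-oxooxane-2-carboxylate (C5 epimers) | CCOC(=O)[C@@H]1CC(=O)C(Br)(CC/C=C(\C)CC/C=C(\C)CCC=C(C)C)CO1
F7 | step 8 | ethyl (2S)-5-bromo-4-hydroxy-5-homofarnesyloxane-2-carboxylate (C4/C5 diastereomers) | CCOC(=O)[C@@H]1CC(O)C(Br)(CC/C=C(\C)CC/C=C(\C)CCC=C(C)C)CO1
F8 | step 8 | ethyl (2S)-5-bromo-5-homofarnesyl-4-(methanesulfonyloxy)oxane-2-carboxylate (C4/C5 diastereomers) | CCOC(=O)[C@@H]1CC(OS(C)(=O)=O)C(Br)(CC/C=C(\C)CC/C=C(\C)CCC=C(C)C)CO1
F9 | step 9 | ethyl (2S,5S)-5-homofarnesyl-4-oxooxane-2-carboxylate | CCOC(=O)[C@@H]1CC(=O)[C@@H](CC/C=C(\C)CC/C=C(\C)CCC=C(C)C)CO1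
F10 | step 9 | ethyl (2S,4R,5S)-4-hydroxy-5-homofarnesyloxane-2-carboxylate | CCOC(=O)[C@@H]1C[C@@H](O)[C@@H](CC/C=C(\C)CC/C=C(\C)CCC=C(C)C)CO1
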